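## Retrosynthetic overview
1. Target 22 ⇒ (phenol tautomer, loss of HBr) 6,6-dibromo enone 20 ⇒ (two enol-silane brominations at C6) β-bromo enone 14 ⇒ (C=O → C–Br) symmetric 2-aryloxycyclohexane-1,3-dione 13.
2. 13 ⇒ (decarboxylation, Dieckmann ring closure) open-chain keto diester 10.
3. Key C–C disconnection: 10 ⇒ intermolecular Michael addition of β-keto ester 8 to ethyl acrylate 9.
4. 8 ⇒ decarboxylative Claisen condensation of aryloxyacetic acid 4 with malonate half-ester 5. 4 ⇒ 2,4-dibromophenol 1 + ethyl bromoacetate 2.
5. Ring order: the 2,4-dibromophenyl ring is bought intact and carries the ether oxygen from step 1. The phenol ring is built as a carbocycle in steps 4–5 and becomes aromatic only in the last step.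

Assumption: the target has no stereogenic element and is achiral, so no enantiocontrol is needed. The stereocentres of 7, 10, 11, 12 and 17 are racemic or labile, and all are erased on aromatisation.

## Route

Step 1
Reactants: 1 2,4-dibromophenol; 2 ethyl bromoacetate
Product: 3 ethyl (2,4-dibromophenoxy)acetate
Conditions: K2CO3, acetone, reflux
Reagents that add atoms: none
Why: Williamson ether synthesis, in which K2CO3 fully deprotonates the acidic phenol and the phenoxide displaces bromide from an activated primary α-bromo ester while the aryl bromides stay inert.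

Step 2
Reactants: 3 ethyl (2,4-dibromophenoxy)acetate
Product: 4 (2,4-dibromophenoxy)acetic acid
Conditions: LiOH·H2O, THF/H2O, rt; then 1 M HCl
Reagents that add atoms: lithium hydroxide, [Li+].[OH-] (its O becomes the acid OH)
Why: Saponification (BAc2) of an unhindered ethyl ester, to which the aryl ether and aryl bromides are inert.

Step 3
Reactants: 4 (2,4-dibromophenoxy)acetic acid; 5 potassium ethyl malonate
Product: 8 ethyl 4-(2,4-dibromophenoxy)-3-oxobutanoate, via 2-(2,4-dibromophenoxy)-1-(imidazol-1-yl)ethan-1-one 6 (not isolated), via 4-(2,4-dibromophenoxy)-2-(ethoxycarbonyl)-3-oxobutanoic acid (as Mg chelate) 7 (not isolated)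
Conditions: CDI, THF, rt; then 5, MgCl2, Et3N, MeCN, rt → 40 °C; 1 M HCl
Reagents that add atoms: 1,1'-carbonyldiimidazole, O=C(n1ccnc1)n1ccnc1 (imidazolyl group of 6 only; nothing of it stays in 8)
Why: Masamune–Brooks decarboxylative Claisen condensation, in which the magnesium enolate of the malonate half-ester C-acylates the acyl imidazolide and loss of CO2 makes the crossed condensation irreversible.

Step 4 (key C–C bond)
Reactants: 8 ethyl 4-(2,4-dibromophenoxy)-3-oxobutanoate; 9 ethyl acrylate (1.05 equiv)
Product: 10 diethyl 2-[(2,4-dibromophenoxy)acetyl]pentanedioate (racemic)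
Conditions: NaOEt (0.1 equiv), EtOH, 0 °C → rt
Reagents that add atoms: none
Why: Intermolecular Michael addition, in which catalytic ethoxide deprotonates only the doubly activated C2–H (pKa about 11) so the bond forms there and not at ArOCH2, one equivalent of acrylate at low temperature limits double addition, and the new stereocentre is racemic and later destroyed.

Step 5
Reactants: 10 diethyl 2-[(2,4-dibromophenoxy)acetyl]pentanedioate
Product: 11 ethyl 3-(2,4-dibromophenoxy)-2,4-dioxocyclohexane-1-carboxylate
Conditions: NaOEt (2.2 equiv), EtOH, reflux; then 2 M HCl, 0 °C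
Reagents that add atoms: none
Why: Dieckmann (intramolecular Claisen) condensation, in which the aryloxy-stabilised carbanion attacks the δ-ester in the only ring closure of feasible size (six) and the equilibrium is pulled by the very stable 1,3-dione enolate, as in the classical acetoacetate/acrylate route to dihydroresorcinols.

Step 6
Reactants: 11 ethyl 3-(2,4-dibromophenoxy)-2,4-dioxocyclohexane-1-carboxylate
Product: 13 2-(2,4-dibromophenoxy)cyclohexane-1,3-dione, via 3-(2,4-dibromophenoxy)-2,4-dioxocyclohexane-1-carboxylic acid 12 (not isolated)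
Conditions: 2 M NaOH aq., reflux; then conc. HCl to pH 1, reflux
Reagents that add atoms: sodium hydroxide, [Na+].[OH-] (O of the carboxyl group of 12 only; lost again as CO2)
Why: Saponification followed by β-keto acid decarboxylation (the dimedone protocol), in which the dione is protected from retro-Claisen cleavage in base as its enolate and dilute acid is too weak to cyclodehydrate onto the deactivated aryl ring.

Step 7
Reactants: 13 2-(2,4-dibromophenoxy)cyclohexane-1,3-dione
Product: 14 3-bromo-2-(2,4-dibromophenoxy)cyclohex-2-en-1-one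
Conditions: Ph3P, Br2, CH2Cl2, 0 °C; then 13, Et3N, 0 °C → rt
Reagents that add atoms: bromine, BrBr (delivered as Ph3PBr2)
Why: Deoxybromination of a vinylogous acid, in which the enol oxygen is activated as an oxyphosphonium ion, bromide enters by conjugate addition–elimination with loss of Ph3PO, and the symmetry of 13 allows only one regioisomer.

Step 8
Reactants: 14 3-bromo-2-(2,4-dibromophenoxy)cyclohex-2-en-1-one
Product: 16 {[5-bromo-6-(2,4-dibromophenoxy)cyclohexa-1,5-dien-1-yl]oxy}trimethylsilane (extractive work-up, used crude under argon), via lithium 5-bromo-6-(2,4-dibromophenoxy)cyclohexa-1,5-dien-1-olate 15 (not isolated)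
Conditions: LiHMDS (1.1 equiv), THF, −78 °C; TMSCl, −78 → 0 °C
Reagents that add atoms: chlorotrimethylsilane, C[Si](C)(C)Cl; lithium hexamethyldisilazide, [Li+].C[Si](C)(C)[N-][Si](C)(C)C (Li of 15 only)
Why: Kinetic α'-deprotonation of an enone gives the cross-conjugated dienolate, which is O-silylated, and the C6–H is far more acidic than any aryl C–H so the hindered amide leaves the aryl and vinyl bromides alone at −78 °C.

Step 9
Reactants: 16 {[5-bromo-6-(2,4-dibromophenoxy)cyclohexa-1,5-dien-1-yl]oxy}trimethylsilane
Product: 17 3,6-dibromo-2-(2,4-dibromophenoxy)cyclohex-2-en-1-one (racemic)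
Conditions: NBS (1.05 equiv), THF, −78 → 0 °C
Reagents that add atoms: N-bromosuccinimide, O=C1CCC(=O)N1Br
Why: Electrophilic α-bromination of a silyl enol ether, in which Br+ attacks C6 (the nucleophilic enol-ether terminus) under neutral conditions that avoid acid-catalysed γ-enolisation and do not touch the deactivated dibromoaryl ring, and the new stereocentre is racemic and later erased.

Step 10
Reactants: 17 3,6-dibromo-2-(2,4-dibromophenoxy)cyclohex-2-en-1-one
Product: 19 {[2,5-dibromo-6-(2,4-dibromophenoxy)cyclohexa-1,5-dien-1-yl]oxy}trimethylsilane (extractive work-up, used crude), via lithium 2,5-dibromo-6-(2,4-dibromophenoxy)cyclohexa-1,5-dien-1-olate 18 (not isolated)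
Conditions: LiHMDS (1.05 equiv), THF, −78 °C; TMSCl, −78 → 0 °C
Reagents that add atoms: chlorotrimethylsilane, C[Si](C)(C)Cl; lithium hexamethyldisilazide, [Li+].C[Si](C)(C)[N-][Si](C)(C)C (Li of 18 only)
Why: Enolisation and O-silylation of an α-bromo ketone, in which the remaining C6–H is acidified by bromine and is removed first, and no Favorskii path exists because the other α-carbon is sp2.

Step 11
Reactants: 19 {[2,5-dibromo-6-(2,4-dibromophenoxy)cyclohexa-1,5-dien-1-yl]oxy}trimethylsilane
Product: 20 3,6,6-tribromo-2-(2,4-dibromophenoxy)cyclohex-2-en-1-one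
Conditions: NBS (1.05 equiv), THF, −78 → 0 °C
Reagents that add atoms: N-bromosuccinimide, O=C1CCC(=O)N1Br
Why: A second electrophilic bromination of a silyl enol ether at the same enol-ether carbon places the gem-dibromide regiospecifically at C6 and supplies the missing oxidation level for aromatisation.

Step 12
Reactants: 20 3,6,6-tribromo-2-(2,4-dibromophenoxy)cyclohex-2-en-1-one
Product: 22 3,6-dibromo-2-(2,4-dibromophenoxy)phenol (target), via 2,5-dibromo-6-(2,4-dibromophenoxy)cyclohexa-2,5-dien-1-one 21 (not isolated)
Conditions: DBU (2.2 equiv), MeCN, 0 °C → rt; 1 M HCl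
Reagents that add atoms: none
Why: Dehydrobromination and aromatisation (E2, then keto–enol tautomerisation), in which only C5–H lies β to the C6 bromines so one HBr is lost to give dienone 21, which tautomerises irreversibly to the phenol with one Br kept at C6, just as 2,2-dibromo-1-tetralone gives 2-bromo-1-naphthol.

## Compound list
1 | 2,4-dibromophenol | Oc1ccc(Br)cc1Br | starting material
2 | ethyl bromoacetate | CCOC(=O)CBr | starting material
3 | ethyl (2,4-dibromophenoxy)acetate | CCOC(=O)COc1ccc(Br)cc1Br | intermediate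
4 | (2,4-dibromophenoxy)acetic acid | OC(=O)COc1ccc(Br)cc1Br | intermediate
5 | potassium ethyl malonate | [K+].[O-]C(=O)CC(=O)OCC | starting material
6 | 2-(2,4-dibromophenoxy)-1-(imidazol-1-yl)ethan-1-one | O=C(COc1ccc(Br)cc1Br)n1ccnc1 | intermediate (not isolated)
7 | 4-(2,4-dibromophenoxy)-2-(ethoxycarbonyl)-3-oxobutanoic acid (racemic, present as Mg chelate) | CCOC(=O)C(C(=O)O)C(=O)COc1ccc(Br)cc1Br | intermediate (not isolated)
8 | ethyl 4-(2,4-dibromophenoxy)-3-oxobutanoate | CCOC(=O)CC(=O)COc1ccc(Br)cc1Br | intermediate
9 | ethyl acrylate | C=CC(=O)OCC | starting material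
10 | diethyl 2-[(2,4-dibromophenoxy)acetyl]pentanedioate (racemic) | CCOC(=O)CCC(C(=O)OCC)C(=O)COc1ccc(Br)cc1Br | intermediate
11 | ethyl 3-(2,4-dibromophenoxy)-2,4-dioxocyclohexane-1-carboxylate (drawn as keto form; largely enolised, stereocentres labile) | CCOC(=O)C1CCC(=O)C(Oc2ccc(Br)cc2Br)C1=O | intermediate
12 | 3-(2,4-dibromophenoxy)-2,4-dioxocyclohexane-1-carboxylic acid (keto form; stereocentres labile) | OC(=O)C1CCC(=O)C(Oc2ccc(Br)cc2Br)C1=O | intermediate (not isolated)
13 | 2-(2,4-dibromophenoxy)cyclohexane-1,3-dione (drawn as diketone; exists mainly as the enol) | O=C1CCCC(=O)C1Oc1ccc(Br)cc1Br | intermediate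
14 | 3-bromo-2-(2,4-dibromophenoxy)cyclohex-2-en-1-one | O=C1CCCC(Br)=C1Oc1ccc(Br)cc1Br | intermediate
15 | lithium 5-bromo-6-(2,4-dibromophenoxy)cyclohexa-1,5-dien-1-olate | [Li+].[O-]C1=CCCC(Br)=C1Oc1ccc(Br)cc1Br | intermediate (not isolated)
16 | {[5-bromo-6-(2,4-dibromophenoxy)cyclohexa-1,5-dien-1-yl]oxy}trimethylsilane | C[Si](C)(C)OC1=CCCC(Br)=C1Oc1ccc(Br)cc1Br | intermediate
17 | 3,6-dibromo-2-(2,4-dibromophenoxy)cyclohex-2-en-1-one (racemic) | O=C1C(Br)CCC(Br)=C1Oc1ccc(Br)cc1Br | intermediate
18 | lithium 2,5-dibromo-6-(2,4-dibromophenoxy)cyclohexa-1,5-dien-1-olate | [Li+].[O-]C1=C(Br)CCC(Br)=C1Oc1ccc(Br)cc1Br | intermediate (not isolated)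
19 | {[2,5-dibromo-6-(2,4-dibromophenoxy)cyclohexa-1,5-dien-1-yl]oxy}trimethylsilane | C[Si](C)(C)OC1=C(Br)CCC(Br)=C1Oc1ccc(Br)cc1Br | intermediate
20 | 3,6,6-tribromo-2-(2,4-dibromophenoxy)cyclohex-2-en-1-one | O=C1C(Br)(Br)CCC(Br)=C1Oc1ccc(Br)cc1Br | intermediate
21 | 2,5-dibromo-6-(2,4-dibromophenoxy)cyclohexa-2,5-dien-1-one | O=C1C(Br)=CCC(Br)=C1Oc1ccc(Br)cc1Br | intermediate (not isolated)
22 | 3,6-dibromo-2-(2,4-dibromophenoxy)phenol (achiral) | Oc1c(Br)ccc(Br)c1Oc1ccc(Br)cc1Br | target

## Step count and risks
Total steps: 12. Longest linear sequence: 12 (1 → 22; 2, 5 and 9 are bought).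

**Step 5 (Dieckmann closure).** 10 rests as its unreactive β-keto ester enolate, and hot ethoxide can also cause retro-Claisen or retro-Michael cleavage. The fallback sets out from 10 and removes the extra ester before ring closure.
- 6 M HCl/AcOH at reflux hydrolyses both esters to 2-[(2,4-dibromophenoxy)acetyl]pentanedioic acid F1.
- F1 loses CO2 in the same pot to give 6-(2,4-dibromophenoxy)-5-oxohexanoic acid F2.
- Fischer esterification (MeOH, cat. H2SO4) gives methyl 6-(2,4-dibromophenoxy)-5-oxohexanoate F3.
- In F3 the aryloxy-stabilised enolate is the most acidic site and the only one that can reach the ester through a six-membered ring. KOtBu in THF (0 °C → rt) closes it directly.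
- The sequence comes back to the route at 13, bypassing 11 and 12.

**Step 7 (direct deoxybromination of the hindered 2-aryloxy dione).** The fallback sets out from 13 and separates activation from displacement.
- MsCl/Et3N in CH2Cl2 at 0 °C gives the isolable enol sulfonate 2-(2,4-dibromophenoxy)-3-oxocyclohex-1-en-1-yl methanesulfonate F4.
- F4 is treated with excess LiBr in warm acetone (BF3·OEt2 assistance if slow). Bromide enters by conjugate addition–elimination.
- The sequence comes back at 14.

**Step 10 (with 11; building the gem-dibromide).** The α-bromo enone may aromatise prematurely, or the bromo enol silane may be sluggish toward NBS. The fallback sets out from 17, aromatises first and installs the last bromine on the arene.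
- DBU in MeCN removes HBr to give 3-bromo-2-(2,4-dibromophenoxy)cyclohexa-2,5-dien-1-one F5.
- F5 tautomerises to 3-bromo-2-(2,4-dibromophenoxy)phenol F6.
- Amine-directed ortho-bromination follows (Br2 and t-BuNH2 premixed in toluene at −30 °C, then F6 at −78 °C → rt). The hydrogen-bonded N-bromoamine delivers bromine to the single free ortho position C6 rather than to the para position next to C3–Br, as in guaiacol → 6-bromoguaiacol.
- The sequence comes back at 22.

## Further compounds
F1 | step 5 | 2-[(2,4-dibromophenoxy)acetyl]pentanedioic acid (racemic) | OC(=O)CCC(C(=O)O)C(=O)COc1ccc(Br)cc1Br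
F2 | step 5 | 6-(2,4-dibromophenoxy)-5-oxohexanoic acid | OC(=O)CCCC(=O)COc1ccc(Br)cc1Br
F3 | step 5 | methyl 6-(2,4-dibromophenoxy)-5-oxohexanoate | COC(=O)CCCC(=O)COc1ccc(Br)cc1Br
F4 | step 7 | 2-(2,4-dibromophenoxy)-3-oxocyclohex-1-en-1-yl methanesulfonate | CS(=O)(=O)OC1=C(Oc2ccc(Br)cc2Br)C(=O)CCC1
F5 | step 10 | 3-bromo-2-(2,4-dibromophenoxy)cyclohexa-2,5-dien-1-one | O=C1C=CCC(Br)=C1Oc1ccc(Br)cc1Br
F6 | step 10 | 3-bromo-2-(2,4-dibromophenoxy)phenol | Oc1cccc(Br)c1Oc1ccc(Br)cc1Br
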